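- Watch the first nucleophile. This flask charges it at 0.263 M against 0.25 M of starting material, which is 1.05 mol per mol, so target formation eats deep into it.

the same everywhere: gas 9.2 mM (held)
- alder: starting material 0.25 M; first nucleophile 0.37 M; run made earlier
- birch: starting material 0.25 M; first nucleophile 0.58 M; run made earlier
- maple: starting material 0.38 M; first nucleophile 0.263 M; run made earlier
- flask: starting material 0.25 M; first nucleophile 0.263 M; time 15 d

| run | time / d | target / % | other capture product / % | starting material / % |
|---|---|---|---|---|
| alder | 1.04 | 81.8 | 6.4 | 0.1 |
| alder | 1.67 | 81.9 | 6.6 | 0.1 |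
| alder | 2.50 | 81.4 | 6.1 | 0.2 |
| alder | 4.00 | 82.0 | 6.0 | 0.4 |
| alder | 8.00 | 82.0 | 6.4 | 0.2 |
| alder | 12.0 | 81.6 | 5.7 | 0 |
| birch | 1.04 | 89.4 | 4.4 | 0 |
| birch | 1.67 | 89.6 | 4.5 | 0.1 |
| birch | 2.50 | 89.1 | 4.2 | 0 |
| birch | 4.00 | 90.0 | 4.6 | 0 |
| birch | 8.00 | 89.2 | 4.6 | 0.3 |
| birch | 12.0 | 89.6 | 4.3 | 0 |
| maple | 1.04 | 61.7 | 9.1 | 0.3 |
| maple | 3.00 | 62.0 | 8.9 | 0 |
| maple | 6.00 | 61.5 | 9.2 | 0 |
| maple | 8.00 | 61.8 | 8.9 | 0.3 |
| maple | 12.0 | 62.2 | 8.9 | 0 |

(each reading ± 0.3 percentage points)

- the earlier runs were read with a standard deviation of 0.3 percentage points
- at the start none of the gas is in solution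
- a reading or a percentage of target counts all its forms, free or not

- share of target in target plus other capture product at 8.0 min
- share of target in target plus other capture product at 6.0 h
- share of target in target plus other capture product at 15 d

- First instants: the gas starts at zero in solution and the first nucleophile stands at its full charge, so I expect a high share of target.
- Middle: gas has entered and the first nucleophile is falling as target forms, so I expect each further portion to split worse and the share to slide.
- End: from the first reading at 1.04 d, the alder, birch and maple runs stay flat, so they give me ends and no rates.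
- I freeze one thing across those ends. Alder gives 51.9 M⁻¹ for the capture number, a selectivity factor in integrated form: the natural log of first nucleophile charged over first nucleophile charged minus target formed, divided by the molar amount of other capture product.
- Birch reads 44.0 M⁻¹ and maple 65.5 M⁻¹, so the number drifts, and I use it only between neighbouring runs.
- This flask shares its starting material charge with alder and its first nucleophile charge with maple, so I take the mean of those two runs: capture number 58.7 M⁻¹ and target 71.8%.
- That calls for 7.82% of other capture product in this flask, so my end share is 90.2%.
- The forecast says 97% at 8.0 min, 92% at 6.0 h and 89.7% at 15 d, noting “Gas must also dissolve from zero”. My end share stands higher than its figure by 0.50 percentage points.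
- The flask gives 96.7%, 89.9% and 89.5%.

    starting material → intermediate (k = 1.60 h⁻¹)
    first nucleophile + intermediate → target (k = 10.0 M⁻¹ h⁻¹)
    second nucleophile + intermediate → other capture product (k = 350 M⁻¹ h⁻¹)
    intermediate → solvolysis product (k = 0.240 h⁻¹)
    crystals ⇌ target, rate k5*(cs5 - [target]) while solid is left; crystals form when [target] > cs5 (solubility = 0.170 M, k = 1.70 h⁻¹)
    gas ⇌ second nucleophile, rate k6*(csat - [second nucleophile]) (kL = 0.460 h⁻¹)
    first nucleophile + target ⇌ idle adduct, settled at all times (K = 10.0 M⁻¹)

- The main reason this flask's share stands at 96.7% at 8.0 min is the drag of the gas passing into second nucleophile: without that drag, the share at that time is 46.0%. The flask's own capture number comes to 55.0 M⁻¹, between alder and maple. The neighbour flask with 0.45 M of first nucleophile lies between alder and birch, so their mean, 47.9 M⁻¹, applied to its 85.8% of target, calls for 5.41% of other capture product, and it holds 5.38%.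

Readings and results were generated by integration on assumed constants; the scatter is artificial.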